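**Plan**

1. Retrosynthesis: the prenyl olefin is cut first (cross-metathesis of an 8-allyl group), then the two phenolic O–benzyl bonds, then C4–C4a of the pyranone (intramolecular acylation), then the two aryl-O–C2 bonds (two aryloxides onto one 3,3-dichloroacrylate carbon), and last C8–CH2 (Claisen rearrangement).
2. Forward: 3,5-bis(benzyloxy)phenol is O-allylated and rearranged to the 2-allylphenol; 4-methoxyphenoxide and then this phenoxide replace the two chlorides of allyl 3,3-dichloroacrylate; the allyl ester is removed; the pyranone, the only ring that is built, closes at C4–C4a; debenzylation and allyl-to-prenyl metathesis finish the route.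
3. Enabling feature: C4a of ring A is ortho to O1 and O5 and para to O7, and it is the only unsubstituted carbon ortho to O1 once C8 carries the allyl group, so an acyl carbon held through O1–C2=C3 can reach and acylate that atom alone.
4. Stereochemistry: the target has no stereocentre and its prenyl olefin has no geometry; the one stereo element on the way, the ketene acetal C2=C3 bond, disappears into the aromatic pyranone.

Key step: step 7

Assumption: the addition–elimination steps may deliver 8 and 9 (and hence 10 to 12) as mixtures of double bond isomers. Each is named and drawn as one isomer (for 9 to 12 the one with the ring A aryloxy group cis to the carbonyl, which is Z by the sequence rules). The mixture can be carried on, because the push–pull C2=C3 bond should isomerize under the conditions of step 7 and is no stereo element of 13.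

**Route**

Step 1
Reactants: 1 3,5-bis(benzyloxy)phenol; 2 allyl bromide (3-bromoprop-1-ene)
Product: 3 1-(allyloxy)-3,5-bis(benzyloxy)benzene
Conditions: K2CO3, acetone, reflux
Reagents that add atoms: none
Why: Williamson ether synthesis, in which the phenoxide is alkylated at oxygen by the primary allylic bromide (SN2) under weak-base, aprotic conditions that disfavour C-allylation.

Step 2
Reactants: 3 1-(allyloxy)-3,5-bis(benzyloxy)benzene
Product: 4 2-allyl-3,5-bis(benzyloxy)phenol
Conditions: PhNEt2, 200 °C, sealed tube
Reagents that add atoms: none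
Why: Aromatic Claisen rearrangement, a [3,3]-sigmatropic shift that moves the allyl group to either of the two equivalent ortho carbons and is followed by rearomatization, at a temperature that aryl benzyl ethers tolerate.

Step 3
Reactants: 5 3,3-dichloroacrylic acid; 2 allyl bromide
Product: 6 allyl 3,3-dichloroacrylate
Conditions: KHCO3, DMF, rt
Reagents that add atoms: none
Why: O-alkylation of the carboxylate by the allylic bromide (SN2) under hydrogencarbonate, a base too weak and too poorly nucleophilic to attack the dichlorovinyl group.

Step 4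
Reactants: 6 allyl 3,3-dichloroacrylate; 7 4-methoxyphenol
Product: 8 allyl (E)-3-chloro-3-(4-methoxyphenoxy)acrylate
Conditions: K2CO3, DMF, 0 °C to rt, 6 in slight excess, 7 added slowly
Reagents that add atoms: none
Why: Nucleophilic vinylic substitution by addition–elimination, in which the phenoxide adds to the β-carbon and chloride leaves, and the donor aryloxy group makes 8 a poorer acceptor than 6, so that one exchange should be the end point.

Step 5
Reactants: 8 allyl (E)-3-chloro-3-(4-methoxyphenoxy)acrylate; 4 2-allyl-3,5-bis(benzyloxy)phenol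
Product: 9 allyl (Z)-3-[2-allyl-3,5-bis(benzyloxy)phenoxy]-3-(4-methoxyphenoxy)acrylate
Conditions: Cs2CO3, MeCN, rt, 8 in slight excess
Reagents that add atoms: none
Why: Second nucleophilic vinylic substitution (addition–elimination), in which the ester-stabilized carbanion adduct should lose chloride far faster than an aryloxide, so that the mixed ketene acetal forms without exchange of the aryloxy group already in place as long as no phenoxide is left over.

Step 6
Reactants: 9 allyl (Z)-3-[2-allyl-3,5-bis(benzyloxy)phenoxy]-3-(4-methoxyphenoxy)acrylate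
Product: 11 (Z)-3-[2-allyl-3,5-bis(benzyloxy)phenoxy]-3-(4-methoxyphenoxy)acrylic acid, via sodium carboxylate 10 (not isolated)
Conditions: Pd(PPh3)4 (cat.), 4-MeC6H4SO2Na, THF/MeOH, rt; ether wash of the aqueous salt solution, then cold aq. NaH2PO4 and extraction; used at once
Reagents that add atoms: none
Why: Tsuji–Trost-type deallylation, in which zerovalent palladium ionizes only the allyl ester and the soft sulfinate traps the allyl fragment irreversibly as a neutral sulfone, in a neutral, non-hydrolytic medium that should spare the ketene acetal, the benzyl ethers and the C-allyl group.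

Step 7
Reactants: 11 (Z)-3-[2-allyl-3,5-bis(benzyloxy)phenoxy]-3-(4-methoxyphenoxy)acrylic acid
Product: 13 8-allyl-5,7-bis(benzyloxy)-2-(4-methoxyphenoxy)-4H-chromen-4-one, via mixed trifluoroacetic anhydride 12 (not isolated)
Conditions: (CF3CO)2O, CH2Cl2 (high dilution), 0 °C to rt; then cold aq. NaHCO3
Reagents that add atoms: none
Why: Proposed new method: trifluoroacetic anhydride turns acid 11 into mixed anhydride 12, which ionizes (helped by the CF3CO2H set free) to an acylium ion that both aryloxy groups stabilize as a ketene-substituted dioxocarbenium ion; this electrophile attacks C4a of ring A and loss of a proton restores the arene. The closest known reaction type is the intramolecular Friedel–Crafts acylation of 3-aryloxyacrylic and 3-aryloxycrotonic acids to chromones (and of aryl hydrogen malonates to 4-hydroxycoumarins), which has not been shown for a 3,3-bis(aryloxy)acrylic acid. The pyranone closes in a 6-exo mode, the acyl C=O bond staying outside the new six-membered ring as C4–C4a forms. No stereocentre is created and the C2=C3 geometry of 11 is erased. The step needs attack by ring A and not by the anisyl ring, and closure within one molecule: C4a is activated by three oxygens (ortho to O1 and O5, para to O7) while the carbons ortho to the anisyl oxygen are activated by one and lie meta to the methoxy group, the single-bond character of C2–C3 in the cation lets either double bond isomer reach C4a, and high dilution holds back acylation at the carbon between the two benzyloxy groups of a second molecule. Water-free conditions keep the ketene acetal from hydrolysis, and the benzyl ethers and the terminal alkene should not react with CF3CO2H at or below room temperature.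

Step 8
Reactants: 13 8-allyl-5,7-bis(benzyloxy)-2-(4-methoxyphenoxy)-4H-chromen-4-one
Product: 14 8-allyl-5,7-dihydroxy-2-(4-methoxyphenoxy)-4H-chromen-4-one
Conditions: BCl3, C6HMe5, CH2Cl2, −78 °C; MeOH quench
Reagents that add atoms: none
Why: Lewis-acid debenzylation with a non-basic cation scavenger, in which BCl3 cleaves both aryl benzyl ethers at low temperature and pentamethylbenzene takes up the benzyl cations by Friedel–Crafts alkylation, so that the terminal alkene, the aryl methyl ether and the 2-aryloxy linkage should stay intact.

Step 9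
Reactants: 14 8-allyl-5,7-dihydroxy-2-(4-methoxyphenoxy)-4H-chromen-4-one
Product: 15 5,7-dihydroxy-2-(4-methoxyphenoxy)-8-(3-methylbut-2-en-1-yl)-4H-chromen-4-one (the target, CNP0274214.0)
Conditions: second-generation Grubbs catalyst RuCl2(=CHPh)(H2IMes)(PCy3) (cat.), 2-methyl-2-butene (large excess), CH2Cl2, 40 °C
Reagents that add atoms: 2-methyl-2-butene, CC=C(C)C
Why: Olefin cross-metathesis, in which the terminal alkene exchanges its methylene end for an isopropylidene unit from the excess trisubstituted olefin, a change well precedented for ortho-allylphenols with free hydroxyl groups and one that creates neither a stereocentre nor a double bond geometry.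

**Compound list**

1 | 3,5-bis(benzyloxy)phenol | Oc1cc(OCc2ccccc2)cc(OCc2ccccc2)c1 | starting material
2 | allyl bromide | C=CCBr | starting material
3 | 1-(allyloxy)-3,5-bis(benzyloxy)benzene | C=CCOc1cc(OCc2ccccc2)cc(OCc2ccccc2)c1 | intermediate
4 | 2-allyl-3,5-bis(benzyloxy)phenol | Oc1cc(OCc2ccccc2)cc(OCc2ccccc2)c1CC=C | intermediate
5 | 3,3-dichloroacrylic acid | OC(=O)C=C(Cl)Cl | starting material
6 | allyl 3,3-dichloroacrylate | C=CCOC(=O)C=C(Cl)Cl | intermediate
7 | 4-methoxyphenol | COc1ccc(O)cc1 | starting material
8 | allyl (E)-3-chloro-3-(4-methoxyphenoxy)acrylate | C=CCOC(=O)/C=C(/Cl)Oc1ccc(OC)cc1 | intermediate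
9 | allyl (Z)-3-[2-allyl-3,5-bis(benzyloxy)phenoxy]-3-(4-methoxyphenoxy)acrylate | C=CCOC(=O)/C=C(\Oc1cc(OCc2ccccc2)cc(OCc2ccccc2)c1CC=C)Oc1ccc(OC)cc1 | intermediate
10 | sodium (Z)-3-[2-allyl-3,5-bis(benzyloxy)phenoxy]-3-(4-methoxyphenoxy)acrylate (not isolated) | [Na+].[O-]C(=O)/C=C(\Oc1cc(OCc2ccccc2)cc(OCc2ccccc2)c1CC=C)Oc1ccc(OC)cc1 | intermediate
11 | (Z)-3-[2-allyl-3,5-bis(benzyloxy)phenoxy]-3-(4-methoxyphenoxy)acrylic acid | OC(=O)/C=C(\Oc1cc(OCc2ccccc2)cc(OCc2ccccc2)c1CC=C)Oc1ccc(OC)cc1 | intermediate
12 | (Z)-3-[2-allyl-3,5-bis(benzyloxy)phenoxy]-3-(4-methoxyphenoxy)acrylic trifluoroacetic anhydride (not isolated) | O=C(OC(=O)C(F)(F)F)/C=C(\Oc1cc(OCc2ccccc2)cc(OCc2ccccc2)c1CC=C)Oc1ccc(OC)cc1 | intermediate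
13 | 8-allyl-5,7-bis(benzyloxy)-2-(4-methoxyphenoxy)-4H-chromen-4-one | COc1ccc(Oc2cc(=O)c3c(OCc4ccccc4)cc(OCc4ccccc4)c(CC=C)c3o2)cc1 | intermediate
14 | 8-allyl-5,7-dihydroxy-2-(4-methoxyphenoxy)-4H-chromen-4-one | COc1ccc(Oc2cc(=O)c3c(O)cc(O)c(CC=C)c3o2)cc1 | intermediate
15 | 5,7-dihydroxy-2-(4-methoxyphenoxy)-8-(3-methylbut-2-en-1-yl)-4H-chromen-4-one | COc1ccc(Oc2cc(=O)c3c(O)cc(O)c(CC=C(C)C)c3o2)cc1 | target

**Count and risks**

Total steps: 9. Longest linear sequence: 7 steps (steps 1, 2, 5, 6, 7, 8, 9; the branch through steps 3 and 4 is equally long).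

Steps most likely to fail:

1. Step 7 (proposed method). The acid may lose CO2 or be hydrolysed at the ketene acetal before it is activated. The anhydride may trifluoroacetylate ring A or the α-carbon, or the acyl cation may acylate a second molecule instead of closing the ring. Fallback with known chemistry, from 4 back to 13, through the established 2-sulfinylchromone displacement:
   - Phenol 4 is acetylated at its one free ortho carbon (Ac2O, BF3·OEt2, CH2Cl2, 0 °C to rt, Fries-type delivery through the BF2 chelate, aqueous work-up) to give 1-[3-allyl-4,6-bis(benzyloxy)-2-hydroxyphenyl]ethan-1-one F1.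
   - The ketone enolate is condensed with CS2 (KOtBu, THF) and closes to 8-allyl-5,7-bis(benzyloxy)-4-hydroxy-2H-chromene-2-thione F2.
   - S-methylation (MeI, K2CO3, acetone) gives 8-allyl-5,7-bis(benzyloxy)-2-(methylsulfanyl)-4H-chromen-4-one F3.
   - One equivalent of mCPBA (CH2Cl2, 0 °C) should oxidize sulfur much faster than the terminal alkene and give racemic 8-allyl-5,7-bis(benzyloxy)-2-(methylsulfinyl)-4H-chromen-4-one F4.
   - 4-Methoxyphenol 7 (K2CO3, DMF, rt) then replaces the sulfinyl group by addition–elimination at C2 and gives 13.

2. Step 6. The ketene acetal may be hydrolysed to an aryl malonate while the carboxylate is handled in water, and the free acid may decarboxylate on concentration. Fallback from 5 back to 13, in which the carboxyl is carried as a tert-butyl ester and set free only inside the medium of the ring closure: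
   - 5 with tert-butyl 2,2,2-trichloroacetimidate (CH2Cl2/cyclohexane, rt) gives tert-butyl 3,3-dichloroacrylate F5.
   - The substitutions of steps 4 and 5 (7 with K2CO3, then 4 with Cs2CO3) give tert-butyl (E)-3-chloro-3-(4-methoxyphenoxy)acrylate F6 and then tert-butyl (Z)-3-[2-allyl-3,5-bis(benzyloxy)phenoxy]-3-(4-methoxyphenoxy)acrylate F7.
   - F7 in CH2Cl2 with CF3CO2H, (CF3CO)2O and anisole (trap for the tert-butyl cation) at 0 °C should lose the tert-butyl group, form the mixed anhydride and cyclize in one flask to 13, so that the free acid never meets water or a work-up.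

3. Step 5. Repeated addition–elimination may exchange the aryloxy groups and scramble the mixed ketene acetal into the two symmetrical ones, and the ortho-substituted phenoxide may add slowly to the deactivated chloroalkene. Fallback from 7 back to 9, which builds the acetal carbon by conjugate addition to an ynol ether and so has no leaving group on that carbon:
   - 7 and trichloroethylene (K2CO3, DMF, 70 °C) give 1-{[(E)-1,2-dichloroethenyl]oxy}-4-methoxybenzene F8.
   - n-BuLi (2 equiv, THF, −78 °C; elimination, then chlorine–lithium exchange) followed by allyl chloroformate gives allyl 3-(4-methoxyphenoxy)prop-2-ynoate F9.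
   - Phenol 4 adds to F9 in conjugate fashion (cat. K2CO3, MeCN, rt) at the carbon that bears the anisyloxy group, anti across the triple bond, and gives 9 with only a catalytic amount of phenoxide ever present.

**Further compounds**

F1 | step 7 | 1-[3-allyl-4,6-bis(benzyloxy)-2-hydroxyphenyl]ethan-1-one | CC(=O)c1c(O)c(CC=C)c(OCc2ccccc2)cc1OCc1ccccc1
F2 | step 7 | 8-allyl-5,7-bis(benzyloxy)-4-hydroxy-2H-chromene-2-thione | Oc1cc(=S)oc2c(CC=C)c(OCc3ccccc3)cc(OCc3ccccc3)c12
F3 | step 7 | 8-allyl-5,7-bis(benzyloxy)-2-(methylsulfanyl)-4H-chromen-4-one | CSc1cc(=O)c2c(OCc3ccccc3)cc(OCc3ccccc3)c(CC=C)c2o1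
F4 | step 7 | 8-allyl-5,7-bis(benzyloxy)-2-(methylsulfinyl)-4H-chromen-4-one (racemic at sulfur) | CS(=O)c1cc(=O)c2c(OCc3ccccc3)cc(OCc3ccccc3)c(CC=C)c2o1
F5 | step 6 | tert-butyl 3,3-dichloroacrylate | CC(C)(C)OC(=O)C=C(Cl)Cl
F6 | step 6 | tert-butyl (E)-3-chloro-3-(4-methoxyphenoxy)acrylate | CC(C)(C)OC(=O)/C=C(/Cl)Oc1ccc(OC)cc1
F7 | step 6 | tert-butyl (Z)-3-[2-allyl-3,5-bis(benzyloxy)phenoxy]-3-(4-methoxyphenoxy)acrylate | CC(C)(C)OC(=O)/C=C(\Oc1cc(OCc2ccccc2)cc(OCc2ccccc2)c1CC=C)Oc1ccc(OC)cc1
F8 | step 5 | 1-{[(E)-1,2-dichloroethenyl]oxy}-4-methoxybenzene | COc1ccc(O/C(Cl)=C\Cl)cc1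
F9 | step 5 | allyl 3-(4-methoxyphenoxy)prop-2-ynoate | C=CCOC(=O)C#COc1ccc(OC)cc1
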